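## Retrosynthetic overview

1. The last operation is a one-pot release of two benzyl ethers, the methyl ether ortho to the ester carbonyl, and one acetate.
2. Key disconnection: the C–C bond between the ester-bearing carbinol carbon and the first CH2 of the heptamethylene chain leading to the resorcinol ring. The same operation also makes the ester C–O bond, so the coupled ester falls apart into an aroyl bromide, butanal and a 5-(hept-6-enyl)resorcinol dibenzyl ether.
3. Enabling feature: that carbinol carbon is an sp3 CH bearing an acyloxy oxygen (it stabilises an α-radical and its C=O can bind nickel), an n-propyl group (= butanal) and an unbranched CH2 (= terminal alkene carbon). The free carbinol carbon in the dodecyl chain on the benzoate ring has the same (R) O/n-propyl/polymethylene pattern and is made the same way with acetyl bromide.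
4. The carboxyl carbon comes from Vilsmeier–Haack formylation and Pinnick oxidation of the 5-alkylresorcinol dimethyl ether. Both alkenyl arenes come from copper-catalysed Grignard couplings of 3,5-dialkoxybenzyl bromides.
5. No ring is formed in the route: both benzene rings are bought.

Key step: step 7

Assumption: L* is a C2-symmetric chiral bis(oxazoline) ligand. The antipode that leads to the (R)-ester is fixed by a test run of step 3 (Mosher analysis of the derived alcohol). The same antipode is taken to serve step 7, because both stereocentres have the same spatial arrangement of O, n-propyl and long chain.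

## Route

Step 1
Reactants: 1 3,5-bis(benzyloxy)benzyl bromide; 2 6-bromohex-1-ene
Product: 4 1,3-bis(benzyloxy)-5-(hept-6-en-1-yl)benzene, via hex-5-enylmagnesium bromide 3 (not isolated)
Conditions: 2, Mg, THF, rt → 40 °C; then 1, Li2CuCl4 (3 mol%), THF, −20 °C → rt
Reagents that add atoms: magnesium, [Mg] (stays in intermediate 3 only)
Why: Copper-catalysed sp3–sp3 cross-coupling of a primary alkyl Grignard reagent with a reactive benzylic bromide (Kochi coupling) should leave the aryl benzyl ethers and the terminal alkene untouched, and no stereocentre is formed.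

Step 2
Reactants: 5 3,5-dimethoxybenzyl bromide; 6 7-bromohept-1-ene
Product: 8 1,3-dimethoxy-5-(oct-7-en-1-yl)benzene, via hept-6-enylmagnesium bromide 7 (not isolated)
Conditions: 6, Mg, THF, rt → 40 °C; then 5, Li2CuCl4 (3 mol%), THF, −20 °C → rt
Reagents that add atoms: magnesium, [Mg] (stays in intermediate 7 only)
Why: The same Kochi-type copper-catalysed Grignard–benzyl bromide coupling as in step 1 should deliver the eight-carbon alkenyl chain in one operation, and no stereocentre is formed.

Step 3
Reactants: 8 1,3-dimethoxy-5-(oct-7-en-1-yl)benzene; 9 butanal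
Product: 11 (4R)-12-(3,5-dimethoxyphenyl)dodecan-4-yl acetate, via 1-bromobutyl acetate 10 (not isolated)
Conditions: 9, AcBr, CH2Cl2, 0 °C → rt, evaporation; then 8, NiBr2·diglyme (8 mol%), L* (10 mol%), (EtO)3SiH, K3PO4·H2O, t-BuOMe, rt
Reagents that add atoms: acetyl bromide, CC(=O)Br
Why: Acetyl bromide adds to butanal to give racemic 10, and the nickel hydride catalysed enantioconvergent hydroalkylation of a terminal olefin with a 1-bromoalkyl ester then joins the planar α-acyloxy radical to the linear alkylnickel species, with the chiral bis(oxazoline) ligand setting the (R) centre under catalyst control.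

Step 4
Reactants: 11 (4R)-12-(3,5-dimethoxyphenyl)dodecan-4-yl acetate
Product: 13 (4R)-12-(2-formyl-3,5-dimethoxyphenyl)dodecan-4-yl acetate, via aryl iminium chloride 12 (not isolated)
Conditions: POCl3, DMF, 0 → 60 °C; then ice/H2O
Reagents that add atoms: N,N-dimethylformamide, CN(C)C=O; water, O; phosphoryl chloride, O=P(Cl)(Cl)Cl (chloride of intermediate 12 only)
Why: Vilsmeier–Haack formylation of 5-alkylresorcinol dimethyl ethers prefers the position ortho to the alkyl chain, ortho to one methoxy group and para to the other, while the acetate and its stereocentre are inert.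

Step 5
Reactants: 13 (4R)-12-(2-formyl-3,5-dimethoxyphenyl)dodecan-4-yl acetate
Product: 14 2-[(9R)-9-acetoxydodecyl]-4,6-dimethoxybenzoic acid
Conditions: NaClO2, NaH2PO4, 2-methylbut-2-ene (large excess), t-BuOH/THF/H2O, 0 °C → rt
Reagents that add atoms: sodium chlorite, [Na+].[O-]Cl=O
Why: Pinnick oxidation converts the hindered aldehyde to the acid under buffered conditions that spare the acetate, and the alkene scavenger intercepts hypochlorous acid before it can chlorinate the electron-rich ring.

Step 6
Reactants: 14 2-[(9R)-9-acetoxydodecyl]-4,6-dimethoxybenzoic acid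
Product: 15 2-[(9R)-9-acetoxydodecyl]-4,6-dimethoxybenzoyl bromide
Conditions: (COBr)2, DMF (cat.), CH2Cl2, 0 °C → rt; evaporation, used at once
Reagents that add atoms: oxalyl bromide, O=C(Br)C(=O)Br
Why: DMF-catalysed conversion of a carboxylic acid into the acyl halide with an oxalyl halide gives only gaseous by-products, so the crude bromide can be used directly, and the acetate and aryl methyl ethers do not react with an acyl bromide in the absence of a Lewis acid.

Step 7
Reactants: 15 2-[(9R)-9-acetoxydodecyl]-4,6-dimethoxybenzoyl bromide; 9 butanal; 4 1,3-bis(benzyloxy)-5-(hept-6-en-1-yl)benzene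
Product: 17 (4R)-11-[3,5-bis(benzyloxy)phenyl]undecan-4-yl 2-[(9R)-9-acetoxydodecyl]-4,6-dimethoxybenzoate, via 1-bromobutyl aroate 16 (not isolated)
Conditions: 15, 9, ZnBr2 (2 mol%), CH2Cl2, −10 °C → rt, evaporation; only then 4, NiBr2·diglyme (10 mol%), L* (12 mol%), (EtO)3SiH, K3PO4·H2O, t-BuOMe, rt
Reagents that add atoms: none
Why: The aroyl bromide ionises easily to an acylium ion stabilised by the 2,4-dimethoxy groups, so the oxygen of butanal can be acylated in spite of the 2,6-disubstitution, and bromide completes the acyl halide–aldehyde addition to 16, a mixture of epimers at the C–Br carbon. In the nickel stage L*Ni–H, made from the nickel bromide, the silane and the phosphate, inserts the terminal alkene of 4 in the anti-Markovnikov sense to a primary alkylnickel species, nickel abstracts bromine from 16, and the planar α-acyloxy radical is captured and released by reductive elimination as the new C(sp3)–C(sp3) bond. The closest known reaction type is the nickel hydride catalysed enantioconvergent hydroalkylation of terminal olefins with racemic 1-bromoalkyl esters, including its variant in which the bromide is made in situ from aldehyde and acyl bromide. No ring is closed. The new carbinol stereocentre is set by the chiral bis(oxazoline)nickel complex, which reads the difference between acyloxy group, n-propyl and H on the radical rather than the negligible difference between n-propyl and the long chain, so both epimers of 16 converge on the (R) product and the remote (R) centre in the acyl part is too far away to interfere. Chemoselectivity is secured by the substrates, since 4 holds the only C=C bond and 16 the only C–Br bond, 4 meets the mixture only after 15 is consumed, and aryl ethers, the acetate and the hindered benzoate do not react with Ni–H or the silane.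

Step 8
Reactants: 17 (4R)-11-[3,5-bis(benzyloxy)phenyl]undecan-4-yl 2-[(9R)-9-acetoxydodecyl]-4,6-dimethoxybenzoate
Product: 19 5'-methoxy-integracin B, (4R)-11-(3,5-dihydroxyphenyl)undecan-4-yl 2-hydroxy-6-[(9R)-9-hydroxydodecyl]-4-methoxybenzoate, via triphenol acetate 18 (not isolated)
Conditions: BCl3, C6HMe5, CH2Cl2, −78 → 0 °C; then MeOH, 0 → 40 °C
Reagents that add atoms: none
Why: Boron trichloride with pentamethylbenzene as cation scavenger cleaves the aryl benzyl ethers, on warming chelation of boron between the ester carbonyl and the ortho-methoxy oxygen directs demethylation to that group alone (the para-methoxy group cannot chelate), and the methanol quench produces HCl in MeOH, which transesterifies the unhindered acetate but not the 2,6-disubstituted benzoate, so no stereocentre is touched.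

## Compound list

1 | 3,5-bis(benzyloxy)benzyl bromide | BrCc1cc(OCc2ccccc2)cc(OCc2ccccc2)c1 | starting material
2 | 6-bromohex-1-ene | C=CCCCCBr | starting material
3 | hex-5-en-1-ylmagnesium bromide | C=CCCCC[Mg]Br | intermediate
4 | 1,3-bis(benzyloxy)-5-(hept-6-en-1-yl)benzene | C=CCCCCCc1cc(OCc2ccccc2)cc(OCc2ccccc2)c1 | intermediate
5 | 3,5-dimethoxybenzyl bromide | COc1cc(CBr)cc(OC)c1 | starting material
6 | 7-bromohept-1-ene | C=CCCCCCBr | starting material
7 | hept-6-en-1-ylmagnesium bromide | C=CCCCCC[Mg]Br | intermediate
8 | 1,3-dimethoxy-5-(oct-7-en-1-yl)benzene | C=CCCCCCCc1cc(OC)cc(OC)c1 | intermediate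
9 | butanal | CCCC=O | starting material
10 | 1-bromobutyl acetate (racemic) | CCCC(Br)OC(C)=O | intermediate
11 | (4R)-12-(3,5-dimethoxyphenyl)dodecan-4-yl acetate | CCC[C@@H](OC(C)=O)CCCCCCCCc1cc(OC)cc(OC)c1 | intermediate
12 | N-{2-[(9R)-9-acetoxydodecyl]-4,6-dimethoxybenzylidene}-N-methylmethanaminium chloride | CCC[C@@H](OC(C)=O)CCCCCCCCc1cc(OC)cc(OC)c1C=[N+](C)C.[Cl-] | intermediate
13 | (4R)-12-(2-formyl-3,5-dimethoxyphenyl)dodecan-4-yl acetate | CCC[C@@H](OC(C)=O)CCCCCCCCc1cc(OC)cc(OC)c1C=O | intermediate
14 | 2-[(9R)-9-acetoxydodecyl]-4,6-dimethoxybenzoic acid | CCC[C@@H](OC(C)=O)CCCCCCCCc1cc(OC)cc(OC)c1C(=O)O | intermediate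
15 | 2-[(9R)-9-acetoxydodecyl]-4,6-dimethoxybenzoyl bromide | CCC[C@@H](OC(C)=O)CCCCCCCCc1cc(OC)cc(OC)c1C(=O)Br | intermediate
16 | (1RS)-1-bromobutyl 2-[(9R)-9-acetoxydodecyl]-4,6-dimethoxybenzoate (both epimers at C–Br) | CCC[C@@H](OC(C)=O)CCCCCCCCc1cc(OC)cc(OC)c1C(=O)OC(Br)CCC | intermediate
17 | (4R)-11-[3,5-bis(benzyloxy)phenyl]undecan-4-yl 2-[(9R)-9-acetoxydodecyl]-4,6-dimethoxybenzoate | CCC[C@@H](OC(C)=O)CCCCCCCCc1cc(OC)cc(OC)c1C(=O)O[C@H](CCC)CCCCCCCc1cc(OCc2ccccc2)cc(OCc2ccccc2)c1 | intermediate
18 | (4R)-11-(3,5-dihydroxyphenyl)undecan-4-yl 2-[(9R)-9-acetoxydodecyl]-6-hydroxy-4-methoxybenzoate | CCC[C@@H](OC(C)=O)CCCCCCCCc1cc(OC)cc(O)c1C(=O)O[C@H](CCC)CCCCCCCc1cc(O)cc(O)c1 | intermediate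
19 | 5'-methoxy-integracin B, (4R)-11-(3,5-dihydroxyphenyl)undecan-4-yl 2-hydroxy-6-[(9R)-9-hydroxydodecyl]-4-methoxybenzoate | CCC[C@@H](O)CCCCCCCCc1cc(OC)cc(O)c1C(=O)O[C@H](CCC)CCCCCCCc1cc(O)cc(O)c1 | target

## Step count and risks

Total step count: 8.
Longest linear sequence: 7 (steps 2–8, from 3,5-dimethoxybenzyl bromide).

**Step 7.**
- What may go wrong: slow or reversible addition of the hindered aroyl bromide to butanal, hydrolysis or simple reduction of the C–Br bond before coupling, and eroded facial selectivity because the bulky aroyl group binds nickel differently from small acyl groups.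
- The fallback joins the fragments through the C–O bond instead. It sets out from 4 and 14 and comes back at 17.
- Olefin 4 would be run through the conditions of step 3 (butanal 9, acetyl bromide, via 10) with the mirror-image ligand to give (4S)-11-[3,5-bis(benzyloxy)phenyl]undecan-4-yl acetate F1.
- Methanolysis (K2CO3, MeOH, rt) would give (4S)-11-[3,5-bis(benzyloxy)phenyl]undecan-4-ol F2.
- A Mitsunobu esterification of acid 14 with this alcohol (PPh3, DIAD, toluene, 0 °C → rt) uses the hindered acid only as the nucleophile. It would invert the carbinol centre and give 17.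

**Step 6.**
- What may go wrong: loss of the electron-rich acyl bromide on concentration through hydrolysis or acylium-type self-acylation of another aromatic ring.
- The fallback avoids any acyl halide. It sets out from 14 and comes back at 16.
- Ruthenium-catalysed anti-Markovnikov addition of acid 14 to but-1-yne ([RuCl2(p-cymene)]2, P(4-ClC6H4)3, DMAP, toluene, 60 °C, sealed vessel) would give (Z)-but-1-en-1-yl 2-[(9R)-9-acetoxydodecyl]-4,6-dimethoxybenzoate F3.
- Markovnikov addition of dry HBr (CH2Cl2, −40 °C), the way 1-bromoethyl esters are made from vinyl esters, would give 16. This enters the nickel stage of step 7 directly.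

**Step 8.**
- What may go wrong: Friedel–Crafts benzylation of the liberated resorcinol ring in spite of the scavenger, over-demethylation at the para-methoxy group under the excess of Lewis acid that the debenzylation needs, or ionisation of the secondary ester C–O bond.
- The fallback changes the protecting-group plan so that no Lewis acid meets the late intermediates. It sets out from 13 and comes back at 18.
- Chelation-controlled demethylation of aldehyde 13 (BCl3, CH2Cl2, −78 → 0 °C) would give (4R)-12-(2-formyl-3-hydroxy-5-methoxyphenyl)dodecan-4-yl acetate F4.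
- Benzylation (BnBr, K2CO3, DMF) would give (4R)-12-[3-(benzyloxy)-2-formyl-5-methoxyphenyl]dodecan-4-yl acetate F5.
- The conditions of step 5 would give 2-[(9R)-9-acetoxydodecyl]-6-(benzyloxy)-4-methoxybenzoic acid F6.
- The conditions of step 6 would give 2-[(9R)-9-acetoxydodecyl]-6-(benzyloxy)-4-methoxybenzoyl bromide F7.
- The conditions of step 7, with 9 and 4, would lead through (1RS)-1-bromobutyl 2-[(9R)-9-acetoxydodecyl]-6-(benzyloxy)-4-methoxybenzoate F8 to (4R)-11-[3,5-bis(benzyloxy)phenyl]undecan-4-yl 2-[(9R)-9-acetoxydodecyl]-6-(benzyloxy)-4-methoxybenzoate F9.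
- Hydrogenolysis (H2, Pd/C, EtOAc/EtOH) would remove all three benzyl ethers to give 18. This is then methanolysed with HCl in MeOH as in the second stage of step 8.

## Further compounds

F1 | step 7 | (4S)-11-[3,5-bis(benzyloxy)phenyl]undecan-4-yl acetate | CC(=O)O[C@@H](CCC)CCCCCCCc1cc(OCc2ccccc2)cc(OCc2ccccc2)c1
F2 | step 7 | (4S)-11-[3,5-bis(benzyloxy)phenyl]undecan-4-ol | O[C@@H](CCC)CCCCCCCc1cc(OCc2ccccc2)cc(OCc2ccccc2)c1
F3 | step 6 | (Z)-but-1-en-1-yl 2-[(9R)-9-acetoxydodecyl]-4,6-dimethoxybenzoate | CCC[C@@H](OC(C)=O)CCCCCCCCc1cc(OC)cc(OC)c1C(=O)O/C=C\CC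
F4 | step 8 | (4R)-12-(2-formyl-3-hydroxy-5-methoxyphenyl)dodecan-4-yl acetate | CCC[C@@H](OC(C)=O)CCCCCCCCc1cc(OC)cc(O)c1C=O
F5 | step 8 | (4R)-12-[3-(benzyloxy)-2-formyl-5-methoxyphenyl]dodecan-4-yl acetate | CCC[C@@H](OC(C)=O)CCCCCCCCc1cc(OC)cc(OCc2ccccc2)c1C=O
F6 | step 8 | 2-[(9R)-9-acetoxydodecyl]-6-(benzyloxy)-4-methoxybenzoic acid | CCC[C@@H](OC(C)=O)CCCCCCCCc1cc(OC)cc(OCc2ccccc2)c1C(=O)O
F7 | step 8 | 2-[(9R)-9-acetoxydodecyl]-6-(benzyloxy)-4-methoxybenzoyl bromide | CCC[C@@H](OC(C)=O)CCCCCCCCc1cc(OC)cc(OCc2ccccc2)c1C(=O)Br
F8 | step 8 | (1RS)-1-bromobutyl 2-[(9R)-9-acetoxydodecyl]-6-(benzyloxy)-4-methoxybenzoate | CCC[C@@H](OC(C)=O)CCCCCCCCc1cc(OC)cc(OCc2ccccc2)c1C(=O)OC(Br)CCC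
F9 | step 8 | (4R)-11-[3,5-bis(benzyloxy)phenyl]undecan-4-yl 2-[(9R)-9-acetoxydodecyl]-6-(benzyloxy)-4-methoxybenzoate | CCC[C@@H](OC(C)=O)CCCCCCCCc1cc(OC)cc(OCc2ccccc2)c1C(=O)O[C@H](CCC)CCCCCCCc1cc(OCc2ccccc2)cc(OCc2ccccc2)c1
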